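## Analysis of the target

The target is the Z-p-coumarate of a bicyclic diterpene diol. It is a decalin (ring A: C1–C5 and C10; ring B: C5–C10) with a 3-methylidenepent-4-enyl chain (C11–C16) on C9, a tertiary carbinol at C8 (methyl C17), a methyl (C19) and an acyloxymethyl group (C18) on C4, and an angular methyl (C20) on C10. There are five stereocentres, (4R,5S,8R,9R,10S), all on or next to ring B. The C10 methyl, H5 and the C4 methyl lie on one face (called β below), so the rings are cis-fused and C18 is α. The C9 chain and the C8 methyl are also β; the 8-hydroxyl is α and trans to the chain. C4 and C10 are quaternary and flank the ring-fusion methine C5, which is the main constructional difficulty. Three groups are sensitive: the cross-conjugated terminal diene (acid, oxidants, hydrogenation, polymerisation), the Z-cinnamate with a free para-phenol (Z to E drift with light, base or nucleophilic catalysts), and the tertiary 8-hydroxyl (dehydration, and closure of an 8,12-ether with any leaving group on C12). These have to enter late and in a workable order. The strategy rests on ring A: with a C1=C2 double bond put back, ring A is the cycloadduct of a diene C3=C2–C1=C10 and a dienophile C4=C5 that are tied together by the four carbons C6–C9 of ring B. The geometry of two alkenes can then set C4, C5 and C10, and a single stereocentre at C9 in the tether can set the face.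

## Retrosynthetic reasoning

**Aryl–alkene bond and ester C–O bond.** Target 37 is cut at the bond between the phenol ring and the alkene, giving the Z-iodoacrylate 35 and boronic acid 36. Ester 35 is cut at the acyl–oxygen bond to diol 33 and acid 34. The Z geometry is bought with 34 and carried through a stereoretentive coupling, the phenol never needs a protecting group, and the labile ester is made last. The acylation has to take the primary C18 hydroxyl and leave the tertiary one, without Z to E drift.

**C12–C13 bond.** Diol 33 comes from its bis-silyl ether 32, which is cut between C12 and C13 to iodide 29 and the four-carbon Grignard reagent 31 made from 30. This places the diene after every oxidation and hydrogenation. Both hydroxyls are silylated (27, then 28 after freeing O12) because an alkoxide or hydroxyl at C8 next to an activated C12 would close the 8,12-ether.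

**C8–O and C8–C17.** Diol 26 is traced to the spiro-epoxide 25, the exocyclic alkene 24 and ketone 23, which comes from ketal 22. Oxygen is put on C8 from the α-face by an electrophilic reagent and C17 becomes the methyl by hydride opening; the same hydride step turns the C4 ester into the C18 carbinol. A direct methyl addition to 23 is expected to come from the same open face and would give the wrong epimer, so it is kept only as a fallback.

**C1=C2.** Decalin 22 comes from octalin 21 by hydrogenation. No stereocentre is involved.

**C5–C10 and C3–C4 (key).** Octalin 21 is opened to the acyclic trienoate 20. This is the only disconnection that removes both rings and three stereocentres (C4, C5, C10) at once and leaves a precursor with a single stereocentre, C9. The forward reaction has to form two quaternary carbons, give the cis fusion, and let C9 choose the diene face.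

**C4=C5.** Trienoate 20 is cut at the enoate double bond to aldehyde 18 and phosphonate 19. A Z-selective olefination is needed because this geometry becomes the C4 configuration. Aldehyde 18 is reached from ester 14 through 15, 16 and 17 by reduction, protection of O12, release of O5 and oxidation.

**C9–C10.** Ester 14 is cut between C9 and C10 to the ketal enoate 11 and the Z-dienyl iodide 5 (used as 12 and 13). A catalytic asymmetric conjugate addition sets C9. The ketal is already in place so that only the ester directs the addition and C9 never sits next to a free ketone.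

**C7–C8.** Enoate 11 comes from keto enoate 10, which is cut at the ketone to acid chloride 7 (from 6) and iodide 8 (as zinc reagent 9). The acceptor is then three steps from a fumarate.

**Dienyl iodide.** Iodide 5 comes from enal 4 and iodo alcohol 3 by methylenation and oxidation, and 3 from alkynol 1 through aluminate 2. The anti hydroalumination fixes the Z geometry that later puts the tether on the inside position of the diene.

## Alternatives that were turned down

**Alternative 1:** The C4–C5 bond of ring A is cut. The cyclohexenone A1 (ring B with C8, C9 and C10 in place, and a chain on C10 ending in the 1,1-disubstituted alkene C4=C19) is treated with Fe(acac)3 and PhSiH3. Hydrogen-atom transfer makes the tertiary C4 radical, which adds 6-exo to C5 of the enone to give the cis-fused decalinone A2.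
- For: the step runs at room temperature without acid. Radical conjugate additions form quaternary carbons well, and 6-exo closure onto a cyclohexenone with an angular substituent normally gives the cis fusion. As a single step it is probably more reliable than the cycloaddition chosen here, and it avoids a strained Z-diene.
- Against: C4 is made from a radical whose two outer groups, methyl and silyloxymethyl, differ little, so its configuration is not fixed by the mechanism. A1 already contains three contiguous stereocentres including quaternary C10, which must be built first. A2 carries a C7 carbonyl and a C8–H, so C8 must still be hydroxylated and C7 deoxygenated.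
- Comparison: the chosen route accepts a harder key step, but takes C4, C5 and C10 from alkene geometry in one operation from a precursor with one stereocentre.

**Alternative 2:** The C13=C16 and C14=C15 bonds are cut. The terminal alkyne A3 is treated with ethylene and second-generation Grubbs catalyst to give the diene A4.
- For: the enyne metathesis is dependable, tolerates the free tertiary hydroxyl and needs no electrophile at C12. For installing the diene it is stronger than the Grignard coupling used here, and it is kept as the fallback for step 22.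
- Against: no ring and no stereocentre is formed. A3 already holds the complete cis-decalin with all five stereocentres, so the real problem is untouched.
- Comparison: the chosen strategy solves the core; the two diene tactics are interchangeable at the end.

**Alternative 3:** The C8–C9 bond of ring B is cut. The keto enoate A5 (ring A complete, a 3-oxobutyl chain on C5 and an acrylate on C10) is reduced with SmI2; the C8 ketyl adds 6-exo to C9 and gives the hydroxy ester A6.
- For: ketyl–enoate cyclisations are well established. This one makes the C8 carbinol and C9 together, with C11–C12 at a useful oxidation level. On that point it is stronger, since the chosen route spends steps 16 to 18 on C8.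
- Against: ring A with C4, C5 and C10 must already exist in A5, so the hardest stereochemical problem is only moved back. Six-membered ketyl closures are less selective than five-membered ones, and here the chain would have to end cis to the C10 methyl next to a quaternary carbon. A6 is a γ-hydroxy ester that would lactonise and later meet the same O8/C12 ether problem.
- Comparison: the chosen route builds both rings and the C4/C5/C10 array in one step and treats C8 afterwards by reagent-controlled chemistry on a rigid bicycle.

Key step: step 13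

## Route

Remark on names: labdane locants are used (C1–C10 decalin, C11–C16 chain on C9, C17 on C8, C18 and C19 on C4, C20 on C10). β is the face of the C10 methyl. All decalins below have 10β-CH3, 5β-H (cis fusion), 4β-CH3 (C19), the C18 carbon 4α, and the C9 chain β with H9 α.

Remark on starting materials: tert-butyl(3-iodopropoxy)dimethylsilane (8), 2-chlorobuta-1,3-diene (30), (2Z)-3-iodoprop-2-enoic acid (34) and (4-hydroxyphenyl)boronic acid (36) are taken as catalogue compounds, so propane-1,3-diol is not needed.

Step 1
Reactants: 1 but-2-yn-1-ol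
Product: 3 (2Z)-3-iodobut-2-en-1-ol, via cyclic sodium alkenylalanate 2 (not isolated)
Conditions: NaAlH2(OCH2CH2OMe)2, THF, 0 °C to rt; then I2, THF, −78 to 0 °C
Reagents that add atoms: iodine, SMILES II
Why: Hydroxyl-directed anti hydroalumination of the propargylic alcohol puts hydride on C2 and aluminium on C3; iodinolysis of the C–Al bond with retention gives the iodide cis to CH2OH.

Step 2
Reactants: 3 (2Z)-3-iodobut-2-en-1-ol
Product: 4 (2Z)-3-iodobut-2-enal
Conditions: MnO2, CH2Cl2, rt, dark
Reagents that add atoms: none
Why: Neutral allylic oxidation on the MnO2 surface; no acid or base is present that could isomerise the Z-iodoenal, which is used without storage.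

Step 3
Reactants: 4 (2Z)-3-iodobut-2-enal
Product: 5 (3Z)-4-iodopenta-1,3-diene
Conditions: Ph3PCH3Br, KN(SiMe3)2, THF, −78 to 0 °C
Reagents that add atoms: methyltriphenylphosphonium bromide, SMILES C[P+](c1ccccc1)(c1ccccc1)c1ccccc1.[Br-]
Why: Wittig methylenation; the unstabilised ylide adds 1,2 to the aldehyde at low temperature and the iodoalkene geometry is untouched. The volatile diene is kept as a solution.

Step 4
Reactants: 6 monomethyl fumarate
Product: 7 methyl (2E)-4-chloro-4-oxobut-2-enoate
Conditions: (COCl)2, DMF (cat.), CH2Cl2, 0 °C to rt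
Reagents that add atoms: oxalyl chloride, SMILES O=C(Cl)C(=O)Cl
Why: Acid chloride formation through the chloroiminium salt of DMF; the E-alkene and the methyl ester are inert.

Step 5
Reactants: 8 tert-butyl(3-iodopropoxy)dimethylsilane; 7 methyl (2E)-4-chloro-4-oxobut-2-enoate
Product: 10 methyl (2E)-7-(tert-butyldimethylsilyloxy)-4-oxohept-2-enoate, via alkylzinc iodide 9 (not isolated)
Conditions: Zn dust, LiCl, THF, 40 °C; then 7, Pd(PPh3)4 (5 mol%), THF, 0 °C to rt
Reagents that add atoms: none
Why: Zinc inserts into the primary C–I bond, and the palladium-catalysed acylation of the alkylzinc with the acid chloride (Negishi acylation) is faster than conjugate addition to the fumarate; the silyl ether and ester are tolerated.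

Step 6
Reactants: 10 methyl (2E)-7-(tert-butyldimethylsilyloxy)-4-oxohept-2-enoate
Product: 11 methyl (2E)-3-{2-[3-(tert-butyldimethylsilyloxy)propyl]-1,3-dioxolan-2-yl}prop-2-enoate
Conditions: Me3SiOCH2CH2OSiMe3, Me3SiOTf (cat.), CH2Cl2, −78 to −20 °C
Reagents that add atoms: 1,2-bis(trimethylsilyloxy)ethane, SMILES C[Si](C)(C)OCCO[Si](C)(C)C
Why: Noyori ketalisation under aprotic conditions, so no free glycol can add to the electron-poor alkene and the silyl ether survives. With C8 masked, only the ester activates the alkene and the later addition must go to C9.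

Step 7
Reactants: 5 (3Z)-4-iodopenta-1,3-diene; 11 methyl (2E)-3-{2-[3-(tert-butyldimethylsilyloxy)propyl]-1,3-dioxolan-2-yl}prop-2-enoate
Product: 14 methyl (3R,4Z)-3-{2-[3-(tert-butyldimethylsilyloxy)propyl]-1,3-dioxolan-2-yl}-4-methylhepta-4,6-dienoate, via dienyllithium 12 (not isolated), via lithium dienyl(trimethoxy)borate 13 (not isolated)
Conditions: t-BuLi (2 equiv), Et2O, −78 °C; B(OMe)3, −78 °C to rt; then 11, Rh(acac)(C2H4)2 (3 mol%), (S)-BINAP (3.3 mol%), dioxane/H2O, 100 °C
Reagents that add atoms: none
Why: Hayashi–Miyaura asymmetric 1,4-addition: the dienyl group passes from boron to rhodium with retention of its geometry, the enoate inserts on one enantioface, and water protonates the rhodium enolate. (S)-BINAP is chosen by analogy with E-crotonates, which it converts into (R)-3-aryl butanoates by attack on the same face of the α-carbon; here that face gives 3R (C9), and the sense is to be confirmed by correlation on the first batch.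

Step 8
Reactants: 14 methyl (3R,4Z)-3-{2-[3-(tert-butyldimethylsilyloxy)propyl]-1,3-dioxolan-2-yl}-4-methylhepta-4,6-dienoate
Product: 15 (3R,4Z)-3-{2-[3-(tert-butyldimethylsilyloxy)propyl]-1,3-dioxolan-2-yl}-4-methylhepta-4,6-dien-1-ol
Conditions: LiAlH4, Et2O, 0 °C
Reagents that add atoms: none
Why: Hydride reduction of the ester to the C12 carbinol; ketal, silyl ether and the unactivated diene are inert.

Step 9
Reactants: 15 (3R,4Z)-3-{2-[3-(tert-butyldimethylsilyloxy)propyl]-1,3-dioxolan-2-yl}-4-methylhepta-4,6-dien-1-ol
Product: 16 2-[(3R,4Z)-1-(4-methoxybenzyloxy)-4-methylhepta-4,6-dien-3-yl]-2-[3-(tert-butyldimethylsilyloxy)propyl]-1,3-dioxolane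
Conditions: NaH, 4-MeOC6H4CH2Cl, Bu4NI (cat.), THF/DMF, 0 °C to rt
Reagents that add atoms: 4-methoxybenzyl chloride, SMILES COc1ccc(CCl)cc1
Why: Williamson etherification; the PMB ether is orthogonal to the silyl ether on O5 now and to the triethylsilyl ethers later, and it withstands acid, hydride and peracid.

Step 10
Reactants: 16 2-[(3R,4Z)-1-(4-methoxybenzyloxy)-4-methylhepta-4,6-dien-3-yl]-2-[3-(tert-butyldimethylsilyloxy)propyl]-1,3-dioxolane
Product: 17 3-{2-[(3R,4Z)-1-(4-methoxybenzyloxy)-4-methylhepta-4,6-dien-3-yl]-1,3-dioxolan-2-yl}propan-1-ol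
Conditions: Bu4NF, THF, 0 °C to rt
Reagents that add atoms: none
Why: Fluoride cleaves the Si–O bond; ketal, PMB ether and diene are unaffected.

Step 11
Reactants: 17 3-{2-[(3R,4Z)-1-(4-methoxybenzyloxy)-4-methylhepta-4,6-dien-3-yl]-1,3-dioxolan-2-yl}propan-1-ol
Product: 18 3-{2-[(3R,4Z)-1-(4-methoxybenzyloxy)-4-methylhepta-4,6-dien-3-yl]-1,3-dioxolan-2-yl}propanal
Conditions: Dess–Martin periodinane, NaHCO3, CH2Cl2, 0 °C to rt
Reagents that add atoms: none
Why: Dess–Martin oxidation of the primary alcohol; the bicarbonate buffer protects the ketal and the Z-diene from the acetic acid released.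

Step 12
Reactants: 18 3-{2-[(3R,4Z)-1-(4-methoxybenzyloxy)-4-methylhepta-4,6-dien-3-yl]-1,3-dioxolan-2-yl}propanal; 19 methyl 2-[bis(2,2,2-trifluoroethoxy)phosphoryl]propanoate
Product: 20 methyl (2Z)-5-{2-[(3R,4Z)-1-(4-methoxybenzyloxy)-4-methylhepta-4,6-dien-3-yl]-1,3-dioxolan-2-yl}-2-methylpent-2-enoate
Conditions: 19, KN(SiMe3)2, 18-crown-6, THF, −78 °C; then 18
Reagents that add atoms: none
Why: Still–Gennari olefination: the electron-poor phosphonate and the dissociated potassium ion make elimination from the first-formed adduct fast, which gives the Z-trisubstituted enoate (ester cis to the chain).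

Step 13
Reactants: 20 methyl (2Z)-5-{2-[(3R,4Z)-1-(4-methoxybenzyloxy)-4-methylhepta-4,6-dien-3-yl]-1,3-dioxolan-2-yl}-2-methylpent-2-enoate
Product: 21 methyl 8,8-(ethylenedioxy)-12-(4-methoxybenzyloxy)-13,14,15,16,17-pentanor-5β-labd-1-en-18-oate
Conditions: Me2AlCl (2.5 equiv), CH2Cl2, −78 to −10 °C
Reagents that add atoms: none
Why: Me2AlCl binds the ester carbonyl and lowers the LUMO of the Z-enoate; the triene then undergoes a concerted, asynchronous, suprafacial [4+2] cycloaddition in which C5 (the β-carbon) bonds to the fully substituted diene terminus C10 ahead of C4 bonding to C3, the closest known reaction type being the Lewis-acid-promoted intramolecular Diels–Alder reaction of terminally activated 1,7,9-decatrienoates with Z-dienes. Ring B closes as the six-membered ring that the four-atom tether C6–C9 forms with the new C5–C10 bond; ring A is the cyclohexene made by the cycloaddition itself, completed by the C3–C4 bond, with the new alkene at C1=C2. The ring fusion is controlled by the Z geometry of C1=C10: a tether on the inside position of the diene can reach C5 only when C6 is exo, which puts the outside methyl and H5 on the same face, so the fusion is cis. C4 is controlled by the Z geometry of the enoate: the methyl stays syn to H5 and the ester syn to C6, so the ester is exo and becomes the α-carbon C18. The diene face is controlled by C9: to avoid 1,3-allylic strain H9 lies in the diene plane, the dioxolane carbon C8 carries the dienophile to one face and the C11 arm sits on the other, which leaves C11 cis to the C10 methyl. The step needs this facial selectivity and freedom from a 1,5-hydrogen shift of the Z-diene and from ionisation of the dioxolane; the conformational bias at C9 secures the first, and a mild, proton-scavenging aluminium Lewis acid at or below −10 °C instead of heat secures the other two.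

Step 14
Reactants: 21 methyl 8,8-(ethylenedioxy)-12-(4-methoxybenzyloxy)-13,14,15,16,17-pentanor-5β-labd-1-en-18-oate
Product: 22 methyl 8,8-(ethylenedioxy)-12-(4-methoxybenzyloxy)-13,14,15,16,17-pentanor-5β-labdan-18-oate
Conditions: H2 (1 atm), 10% Pd/C, pyridine (0.5 equiv), EtOAc, rt
Reagents that add atoms: none
Why: Heterogeneous hydrogenation of the cis-disubstituted ring alkene; pyridine suppresses hydrogenolysis of the benzylic ether, and no stereocentre is formed.

Step 15
Reactants: 22 methyl 8,8-(ethylenedioxy)-12-(4-methoxybenzyloxy)-13,14,15,16,17-pentanor-5β-labdan-18-oate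
Product: 23 methyl 12-(4-methoxybenzyloxy)-8-oxo-13,14,15,16,17-pentanor-5β-labdan-18-oate
Conditions: pyridinium p-toluenesulfonate (cat.), acetone/H2O, 55 °C
Reagents that add atoms: water, SMILES O
Why: Acid-catalysed hydrolysis of the dioxolane through the oxocarbenium ion; the weak acid is chosen so that the ketone does not enolise towards C9, and the PMB ether and hindered ester survive.

Step 16
Reactants: 23 methyl 12-(4-methoxybenzyloxy)-8-oxo-13,14,15,16,17-pentanor-5β-labdan-18-oate
Product: 24 methyl 12-(4-methoxybenzyloxy)-13,14,15,16-tetranor-5β-labd-8(17)-en-18-oate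
Conditions: Cp2TiMe2, toluene/THF, 65 °C, dark
Reagents that add atoms: dimethyltitanocene, SMILES C[Ti+2]C.c1cc[cH-]c1.c1cc[cH-]c1
Why: Petasis methylenation through Cp2Ti=CH2 and an oxatitanacyclobutane; the reagent is not basic, so the α-stereocentre C9 is not epimerised, and the ketone reacts ahead of the α-quaternary ester.

Step 17
Reactants: 24 methyl 12-(4-methoxybenzyloxy)-13,14,15,16-tetranor-5β-labd-8(17)-en-18-oate
Product: 25 methyl 8α,17-epoxy-12-(4-methoxybenzyloxy)-13,14,15,16-tetranor-5β-labdan-18-oate
Conditions: m-CPBA, NaHCO3, CH2Cl2, 0 °C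
Reagents that add atoms: 3-chloroperoxybenzoic acid, SMILES OOC(=O)c1cccc(Cl)c1
Why: Prilezhaev epoxidation of the exocyclic alkene. In the ring B chair with the C9 chain equatorial, the C10 methyl is axial and syn to the β approach to C8 and the chain also lies on the β side, so the peracid should deliver oxygen to the α-face.

Step 18
Reactants: 25 methyl 8α,17-epoxy-12-(4-methoxybenzyloxy)-13,14,15,16-tetranor-5β-labdan-18-oate
Product: 26 12-(4-methoxybenzyloxy)-13,14,15,16-tetranor-5β-labdane-8α,18-diol
Conditions: LiAlH4, THF, 0 °C to reflux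
Reagents that add atoms: none
Why: Hydride opens the spiro-epoxide by SN2 attack at the primary carbon C17, which leaves the 8α-hydroxyl and makes the 8β-methyl without touching the C8–O bond; the same reagent reduces the neopentyl ester to the C18 carbinol.

Step 19
Reactants: 26 12-(4-methoxybenzyloxy)-13,14,15,16-tetranor-5β-labdane-8α,18-diol
Product: 27 8α,18-bis(triethylsilyloxy)-12-(4-methoxybenzyloxy)-13,14,15,16-tetranor-5β-labdane
Conditions: Et3SiOTf, 2,6-lutidine, CH2Cl2, −78 to 0 °C
Reagents that add atoms: triethylsilyl trifluoromethanesulfonate, SMILES CC[Si](CC)(CC)OS(=O)(=O)C(F)(F)F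
Why: The silyl triflate silylates the tertiary as well as the primary hydroxyl. Masking O8 is what prevents closure of the 8,12-ether in steps 21 and 22.

Step 20
Reactants: 27 8α,18-bis(triethylsilyloxy)-12-(4-methoxybenzyloxy)-13,14,15,16-tetranor-5β-labdane
Product: 28 8α,18-bis(triethylsilyloxy)-13,14,15,16-tetranor-5β-labdan-12-ol
Conditions: DDQ, CH2Cl2/pH 7 buffer, 0 °C to rt
Reagents that add atoms: none
Why: Oxidative cleavage of the PMB ether by benzylic hydride abstraction and hydrolysis of the oxocarbenium ion; the buffer keeps the silyl ethers intact, and no alkene is present.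

Step 21
Reactants: 28 8α,18-bis(triethylsilyloxy)-13,14,15,16-tetranor-5β-labdan-12-ol
Product: 29 12-iodo-8α,18-bis(triethylsilyloxy)-13,14,15,16-tetranor-5β-labdane
Conditions: I2, PPh3, imidazole, CH2Cl2, 0 °C to rt
Reagents that add atoms: iodine, SMILES II
Why: Appel-type iodination (Garegg–Samuelsson conditions): iodide displaces the alkoxyphosphonium ion at the unhindered primary C12 by SN2.

Step 22
Reactants: 29 12-iodo-8α,18-bis(triethylsilyloxy)-13,14,15,16-tetranor-5β-labdane; 30 2-chlorobuta-1,3-diene
Product: 32 8α,18-bis(triethylsilyloxy)-5β-labda-13(16),14-diene, via buta-1,3-dien-2-ylmagnesium chloride 31 (not isolated)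
Conditions: 30, Mg, ZnCl2 (cat.), THF, 50 °C; then 29, Li2CuCl4 (3 mol%), THF, −20 to 0 °C
Reagents that add atoms: none
Why: Copper-catalysed cross-coupling of a Grignard reagent with a primary alkyl iodide (Kochi coupling) forms the C12–C13 bond and delivers the 2-substituted butadiene directly; silyl ethers are inert to the Grignard reagent.

Step 23
Reactants: 32 8α,18-bis(triethylsilyloxy)-5β-labda-13(16),14-diene
Product: 33 5β-labda-13(16),14-diene-8α,18-diol
Conditions: Bu4NF, THF, rt to 45 °C
Reagents that add atoms: none
Why: Fluoride removes both triethylsilyl groups under non-acidic conditions that the diene and the tertiary alcohol tolerate.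

Step 24
Reactants: 33 5β-labda-13(16),14-diene-8α,18-diol; 34 (2Z)-3-iodoprop-2-enoic acid
Product: 35 8α-hydroxy-5β-labda-13(16),14-dien-18-yl (2Z)-3-iodoprop-2-enoate
Conditions: 34, N,N'-diisopropylcarbodiimide, DMAP (0.1 equiv), CH2Cl2, −20 to 0 °C, dark
Reagents that add atoms: none
Why: Steglich esterification; the primary C18 hydroxyl is acylated and the hindered tertiary C8 hydroxyl is not. Low temperature and little DMAP limit addition–elimination at C3 of the iodoacrylate, which is the path to the E isomer.

Step 25
Reactants: 35 8α-hydroxy-5β-labda-13(16),14-dien-18-yl (2Z)-3-iodoprop-2-enoate; 36 (4-hydroxyphenyl)boronic acid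
Product: 37 8α-hydroxy-5β-labda-13(16),14-dien-18-yl (2Z)-3-(4-hydroxyphenyl)prop-2-enoate, the (4R,5S,8R,9R,10S) target
Conditions: 36, Pd(PPh3)4 (5 mol%), K2CO3, THF/H2O, 40 °C, dark
Reagents that add atoms: none
Why: Suzuki–Miyaura coupling: oxidative addition into the alkenyl C–I bond, transmetalation and reductive elimination all proceed with retention, so the Z geometry of 35 is carried into the coumarate. The free phenol and the tertiary alcohol are tolerated, and the mild base, low temperature and darkness guard the Z-enoate.

## Compound list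

1 | but-2-yn-1-ol | CC#CCO | starting material
2 | cyclic sodium alkenylalanate (sodium 2,2-bis(2-methoxyethoxy)-3-methyl-2,5-dihydro-1,2-oxaluminol-2-uide) | [Na+].CC1=CCO[Al-]1(OCCOC)OCCOC | intermediate (not isolated)
3 | (2Z)-3-iodobut-2-en-1-ol | C/C(I)=C/CO | intermediate
4 | (2Z)-3-iodobut-2-enal | C/C(I)=C/C=O | intermediate
5 | (3Z)-4-iodopenta-1,3-diene | C=C/C=C(/C)I | intermediate
6 | monomethyl fumarate | COC(=O)/C=C/C(=O)O | starting material
7 | methyl (2E)-4-chloro-4-oxobut-2-enoate | COC(=O)/C=C/C(=O)Cl | intermediate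
8 | tert-butyl(3-iodopropoxy)dimethylsilane | CC(C)(C)[Si](C)(C)OCCCI | starting material
9 | [3-(tert-butyldimethylsilyloxy)propyl]zinc iodide | CC(C)(C)[Si](C)(C)OCCC[Zn]I | intermediate (not isolated)
10 | methyl (2E)-7-(tert-butyldimethylsilyloxy)-4-oxohept-2-enoate | COC(=O)/C=C/C(=O)CCCO[Si](C)(C)C(C)(C)C | intermediate
11 | methyl (2E)-3-{2-[3-(tert-butyldimethylsilyloxy)propyl]-1,3-dioxolan-2-yl}prop-2-enoate | COC(=O)/C=C/C1(CCCO[Si](C)(C)C(C)(C)C)OCCO1 | intermediate
12 | (2E)-penta-2,4-dien-2-yllithium (lithium cis to the vinyl group) | C=C/C=C(/C)[Li] | intermediate (not isolated)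
13 | lithium trimethoxy[(2E)-penta-2,4-dien-2-yl]borate (boron cis to the vinyl group) | [Li+].C=C/C=C(/C)[B-](OC)(OC)OC | intermediate (not isolated)
14 | methyl (3R,4Z)-3-{2-[3-(tert-butyldimethylsilyloxy)propyl]-1,3-dioxolan-2-yl}-4-methylhepta-4,6-dienoate | C=C/C=C(/C)[C@@H](CC(=O)OC)C1(CCCO[Si](C)(C)C(C)(C)C)OCCO1 | intermediate
15 | (3R,4Z)-3-{2-[3-(tert-butyldimethylsilyloxy)propyl]-1,3-dioxolan-2-yl}-4-methylhepta-4,6-dien-1-ol | C=C/C=C(/C)[C@@H](CCO)C1(CCCO[Si](C)(C)C(C)(C)C)OCCO1 | intermediate
16 | 2-[(3R,4Z)-1-(4-methoxybenzyloxy)-4-methylhepta-4,6-dien-3-yl]-2-[3-(tert-butyldimethylsilyloxy)propyl]-1,3-dioxolane | C=C/C=C(/C)[C@@H](CCOCc1ccc(OC)cc1)C1(CCCO[Si](C)(C)C(C)(C)C)OCCO1 | intermediate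
17 | 3-{2-[(3R,4Z)-1-(4-methoxybenzyloxy)-4-methylhepta-4,6-dien-3-yl]-1,3-dioxolan-2-yl}propan-1-ol | C=C/C=C(/C)[C@@H](CCOCc1ccc(OC)cc1)C1(CCCO)OCCO1 | intermediate
18 | 3-{2-[(3R,4Z)-1-(4-methoxybenzyloxy)-4-methylhepta-4,6-dien-3-yl]-1,3-dioxolan-2-yl}propanal | C=C/C=C(/C)[C@@H](CCOCc1ccc(OC)cc1)C1(CCC=O)OCCO1 | intermediate
19 | methyl 2-[bis(2,2,2-trifluoroethoxy)phosphoryl]propanoate | COC(=O)C(C)P(=O)(OCC(F)(F)F)OCC(F)(F)F | starting material
20 | methyl (2Z)-5-{2-[(3R,4Z)-1-(4-methoxybenzyloxy)-4-methylhepta-4,6-dien-3-yl]-1,3-dioxolan-2-yl}-2-methylpent-2-enoate | C=C/C=C(/C)[C@@H](CCOCc1ccc(OC)cc1)C1(CC/C=C(/C)C(=O)OC)OCCO1 | intermediate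
21 | methyl 8,8-(ethylenedioxy)-12-(4-methoxybenzyloxy)-13,14,15,16,17-pentanor-5β-labd-1-en-18-oate | COc1ccc(COCC[C@@H]2[C@@]3(C)C=CC[C@@](C)(C(=O)OC)[C@H]3CCC24OCCO4)cc1 | intermediate
22 | methyl 8,8-(ethylenedioxy)-12-(4-methoxybenzyloxy)-13,14,15,16,17-pentanor-5β-labdan-18-oate | COc1ccc(COCC[C@@H]2[C@@]3(C)CCC[C@@](C)(C(=O)OC)[C@H]3CCC24OCCO4)cc1 | intermediate
23 | methyl 12-(4-methoxybenzyloxy)-8-oxo-13,14,15,16,17-pentanor-5β-labdan-18-oate | COc1ccc(COCC[C@@H]2[C@@]3(C)CCC[C@@](C)(C(=O)OC)[C@H]3CCC2=O)cc1 | intermediate
24 | methyl 12-(4-methoxybenzyloxy)-13,14,15,16-tetranor-5β-labd-8(17)-en-18-oate | COc1ccc(COCC[C@@H]2[C@@]3(C)CCC[C@@](C)(C(=O)OC)[C@H]3CCC2=C)cc1 | intermediate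
25 | methyl 8α,17-epoxy-12-(4-methoxybenzyloxy)-13,14,15,16-tetranor-5β-labdan-18-oate | COc1ccc(COCC[C@@H]2[C@@]3(C)CCC[C@@](C)(C(=O)OC)[C@H]3CC[C@]24CO4)cc1 | intermediate
26 | 12-(4-methoxybenzyloxy)-13,14,15,16-tetranor-5β-labdane-8α,18-diol | COc1ccc(COCC[C@@H]2[C@@]3(C)CCC[C@@](C)(CO)[C@H]3CC[C@@]2(C)O)cc1 | intermediate
27 | 8α,18-bis(triethylsilyloxy)-12-(4-methoxybenzyloxy)-13,14,15,16-tetranor-5β-labdane | COc1ccc(COCC[C@@H]2[C@@]3(C)CCC[C@@](C)(CO[Si](CC)(CC)CC)[C@H]3CC[C@@]2(C)O[Si](CC)(CC)CC)cc1 | intermediate
28 | 8α,18-bis(triethylsilyloxy)-13,14,15,16-tetranor-5β-labdan-12-ol | OCC[C@@H]1[C@@]2(C)CCC[C@@](C)(CO[Si](CC)(CC)CC)[C@H]2CC[C@@]1(C)O[Si](CC)(CC)CC | intermediate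
29 | 12-iodo-8α,18-bis(triethylsilyloxy)-13,14,15,16-tetranor-5β-labdane | ICC[C@@H]1[C@@]2(C)CCC[C@@](C)(CO[Si](CC)(CC)CC)[C@H]2CC[C@@]1(C)O[Si](CC)(CC)CC | intermediate
30 | 2-chlorobuta-1,3-diene | C=CC(Cl)=C | starting material
31 | buta-1,3-dien-2-ylmagnesium chloride | C=CC(=C)[Mg]Cl | intermediate (not isolated)
32 | 8α,18-bis(triethylsilyloxy)-5β-labda-13(16),14-diene | C=CC(=C)CC[C@@H]1[C@@]2(C)CCC[C@@](C)(CO[Si](CC)(CC)CC)[C@H]2CC[C@@]1(C)O[Si](CC)(CC)CC | intermediate
33 | 5β-labda-13(16),14-diene-8α,18-diol | C=CC(=C)CC[C@@H]1[C@@]2(C)CCC[C@@](C)(CO)[C@H]2CC[C@@]1(C)O | intermediate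
34 | (2Z)-3-iodoprop-2-enoic acid | OC(=O)/C=C\I | starting material
35 | 8α-hydroxy-5β-labda-13(16),14-dien-18-yl (2Z)-3-iodoprop-2-enoate | C=CC(=C)CC[C@@H]1[C@@]2(C)CCC[C@@](C)(COC(=O)/C=C\I)[C@H]2CC[C@@]1(C)O | intermediate
36 | (4-hydroxyphenyl)boronic acid | OB(O)c1ccc(O)cc1 | starting material
37 | 8α-hydroxy-5β-labda-13(16),14-dien-18-yl (2Z)-3-(4-hydroxyphenyl)prop-2-enoate, (4R,5S,8R,9R,10S) | C=CC(=C)CC[C@@H]1[C@@]2(C)CCC[C@@](C)(COC(=O)/C=C\c3ccc(O)cc3)[C@H]2CC[C@@]1(C)O | target

## Step count and least certain steps

Total: 25 steps. Longest linear sequence: 22 steps (steps 1–3 and 7–25 from 1; the branch from 6 through steps 4–6 is equally long).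

**Step 13 (key step).** The cycloaddition may be too slow at low temperature, because the s-cis diene is strained with C9 on the inside position and two quaternary carbons are being formed. Warming then invites ionisation of the dioxolane by the aluminium Lewis acid, with loss of the C9 stereocentre, and purely thermal activation invites the 1,5-hydrogen shift of H9 along the Z-diene. Fallback: use a more reactive dienophile. Starting from 20, i-Bu2AlH at −78 °C gives the (2Z)-allylic alcohol F1, and MnO2 gives the (2Z)-2-methyl enal F2. F2 should cyclise in toluene at 80–110 °C, below the range of the hydrogen shift and without Lewis acid, to the C18 aldehyde F3. Oxidation with NaClO2 and 2-methylbut-2-ene gives acid F4, and Me3SiCHN2 returns the route to 21.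

**Step 7.** Insertion of the hindered ketal enoate into the hindered dienyl–rhodium bond may be slower than protodeboronation of 13, the dienyl–rhodium species may lose its geometry, and the enantioface sense rests on analogy. Fallback: an auxiliary-controlled cuprate addition. Starting from 11, LiOH gives acid F5, which is joined through its pivaloyl mixed anhydride to (4S)-4-phenyl-1,3-oxazolidin-2-one to give the enoyl imide F6. Dienyllithium 12 is converted with MgBr2·OEt2 into (2Z)-penta-2,4-dien-2-ylmagnesium bromide F7, which adds with CuBr·SMe2 at −40 °C to the magnesium-chelated s-cis imide on the face opposite the phenyl group and gives the (3R)-adduct F8. LiBH4 cleaves the auxiliary and returns the route to 15.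

**Step 17.** Facial selectivity of the epoxidation may be poor or reversed if ring B reacts through the chair in which the C10 methyl no longer screens the β-face of C8. Fallback: if oxygen prefers the β-face, carbon is delivered to that face instead. Starting from 23, MeMgBr with CeCl3 at −78 °C adds to the ketone and spares the hindered ester, giving the 8α-hydroxy-8β-methyl ester F9; LiAlH4 then reduces the ester and returns the route to 26.

**Step 22.** The dienyl Grignard reagent may react through its allenic form, or the iodide may be reduced by halogen–metal exchange, so that the 2-substituted diene is not the main product. Fallback: build the diene from an alkyne. Starting from 29, LiC≡CH·H2NCH2CH2NH2 in DMSO gives the terminal alkyne F10, and enyne metathesis with ethylene and second-generation Grubbs catalyst returns the route to 32.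

**Step 24 (with step 25).** Acylation of the neopentyl C18 hydroxyl is slow, and during it the Z-iodoacrylate may drift to E by addition–elimination of DMAP or iodide; step 25 would then carry the wrong geometry forward. Fallback: make the Z-alkene on the substrate. Starting from 33, [bis(2,2,2-trifluoroethoxy)phosphoryl]acetic acid and a carbodiimide give the C18 phosphonoacetate F11. Still–Gennari olefination (KN(SiMe3)2, 18-crown-6, −78 °C) with 4-(tert-butyldimethylsilyloxy)benzaldehyde gives the silyl-protected Z-coumarate F12, and Bu4NF buffered with acetic acid returns the route to 37.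

## Further compounds

F1 | step 13 | (2Z)-5-{2-[(3R,4Z)-1-(4-methoxybenzyloxy)-4-methylhepta-4,6-dien-3-yl]-1,3-dioxolan-2-yl}-2-methylpent-2-en-1-ol | C=C/C=C(/C)[C@@H](CCOCc1ccc(OC)cc1)C1(CC/C=C(/C)CO)OCCO1
F2 | step 13 | (2Z)-5-{2-[(3R,4Z)-1-(4-methoxybenzyloxy)-4-methylhepta-4,6-dien-3-yl]-1,3-dioxolan-2-yl}-2-methylpent-2-enal | C=C/C=C(/C)[C@@H](CCOCc1ccc(OC)cc1)C1(CC/C=C(/C)C=O)OCCO1
F3 | step 13 | 8,8-(ethylenedioxy)-12-(4-methoxybenzyloxy)-13,14,15,16,17-pentanor-5β-labd-1-en-18-al | COc1ccc(COCC[C@@H]2[C@@]3(C)C=CC[C@@](C)(C=O)[C@H]3CCC24OCCO4)cc1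
F4 | step 13 | 8,8-(ethylenedioxy)-12-(4-methoxybenzyloxy)-13,14,15,16,17-pentanor-5β-labd-1-en-18-oic acid | COc1ccc(COCC[C@@H]2[C@@]3(C)C=CC[C@@](C)(C(=O)O)[C@H]3CCC24OCCO4)cc1
F5 | step 7 | (2E)-3-{2-[3-(tert-butyldimethylsilyloxy)propyl]-1,3-dioxolan-2-yl}prop-2-enoic acid | OC(=O)/C=C/C1(CCCO[Si](C)(C)C(C)(C)C)OCCO1
F6 | step 7 | (4S)-3-[(2E)-3-{2-[3-(tert-butyldimethylsilyloxy)propyl]-1,3-dioxolan-2-yl}prop-2-enoyl]-4-phenyl-1,3-oxazolidin-2-one | O=C(/C=C/C1(CCCO[Si](C)(C)C(C)(C)C)OCCO1)N1[C@@H](c2ccccc2)COC1=O
F7 | step 7 | (2Z)-penta-2,4-dien-2-ylmagnesium bromide | C=C/C=C(/C)[Mg]Br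
F8 | step 7 | (4S)-3-[(3R,4Z)-3-{2-[3-(tert-butyldimethylsilyloxy)propyl]-1,3-dioxolan-2-yl}-4-methylhepta-4,6-dienoyl]-4-phenyl-1,3-oxazolidin-2-one | C=C/C=C(/C)[C@@H](CC(=O)N1[C@@H](c2ccccc2)COC1=O)C1(CCCO[Si](C)(C)C(C)(C)C)OCCO1
F9 | step 17 | methyl 8α-hydroxy-12-(4-methoxybenzyloxy)-13,14,15,16-tetranor-5β-labdan-18-oate | COc1ccc(COCC[C@@H]2[C@@]3(C)CCC[C@@](C)(C(=O)OC)[C@H]3CC[C@@]2(C)O)cc1
F10 | step 22 | 8α,18-bis(triethylsilyloxy)-15,16-dinor-5β-labd-13-yne | C#CCC[C@@H]1[C@@]2(C)CCC[C@@](C)(CO[Si](CC)(CC)CC)[C@H]2CC[C@@]1(C)O[Si](CC)(CC)CC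
F11 | step 24 | 8α-hydroxy-5β-labda-13(16),14-dien-18-yl [bis(2,2,2-trifluoroethoxy)phosphoryl]acetate | C=CC(=C)CC[C@@H]1[C@@]2(C)CCC[C@@](C)(COC(=O)CP(=O)(OCC(F)(F)F)OCC(F)(F)F)[C@H]2CC[C@@]1(C)O
F12 | step 24 | 8α-hydroxy-5β-labda-13(16),14-dien-18-yl (2Z)-3-[4-(tert-butyldimethylsilyloxy)phenyl]prop-2-enoate | C=CC(=C)CC[C@@H]1[C@@]2(C)CCC[C@@](C)(COC(=O)/C=C\c3ccc(O[Si](C)(C)C(C)(C)C)cc3)[C@H]2CC[C@@]1(C)O
A1 | alternative 1 | 4-{4-[(tert-butyldimethylsilyloxy)methyl]pent-4-en-1-yl}-5-[2-(4-methoxybenzyloxy)ethyl]-4,6-dimethylcyclohex-2-en-1-one (ring B enone, configuration as in the SMILES) | COc1ccc(COCC[C@@H]2[C@@](C)(CCCC(=C)CO[Si](C)(C)C(C)(C)C)C=CC(=O)[C@H]2C)cc1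
A2 | alternative 1 | 18-(tert-butyldimethylsilyloxy)-12-(4-methoxybenzyloxy)-13,14,15,16-tetranor-5β,8βH-labdan-7-one | COc1ccc(COCC[C@@H]2[C@@]3(C)CCC[C@@](C)(CO[Si](C)(C)C(C)(C)C)[C@H]3CC(=O)[C@H]2C)cc1
A3 | alternative 2 | 18-(tert-butyldimethylsilyloxy)-15,16-dinor-5β-labd-13-yn-8α-ol | C#CCC[C@@H]1[C@@]2(C)CCC[C@@](C)(CO[Si](C)(C)C(C)(C)C)[C@H]2CC[C@@]1(C)O
A4 | alternative 2 | 18-(tert-butyldimethylsilyloxy)-5β-labda-13(16),14-dien-8α-ol | C=CC(=C)CC[C@@H]1[C@@]2(C)CCC[C@@](C)(CO[Si](C)(C)C(C)(C)C)[C@H]2CC[C@@]1(C)O
A5 | alternative 3 | methyl (2E)-3-{3-[(tert-butyldimethylsilyloxy)methyl]-1,3-dimethyl-2-(3-oxobutyl)cyclohexyl}prop-2-enoate (ring A, configuration as in the SMILES) | COC(=O)/C=C/[C@@]1(C)CCC[C@@](C)(CO[Si](C)(C)C(C)(C)C)[C@H]1CCC(C)=O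
A6 | alternative 3 | methyl 18-(tert-butyldimethylsilyloxy)-8α-hydroxy-13,14,15,16-tetranor-5β-labdan-12-oate | COC(=O)C[C@@H]1[C@@]2(C)CCC[C@@](C)(CO[Si](C)(C)C(C)(C)C)[C@H]2CC[C@@]1(C)O
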